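Ring A (C1 OH, C2 O-aryl, C3 Br, C4 Br, C5 H, C6 Br) holds its two oxygen-bearing carbons C1 and C2 between bromines at C3 and C6, which are para to each other. This lets C3–C4–C5–C6 come from the four carbons of mirror-symmetric 2,5-dibromothiophene 1,1-dioxide. C1–C2 comes from the O-silyl ketene acetal of methyl (2-bromophenoxy)acetate, which already carries ring B and the ether bond. One inverse-demand [4+2] cycloaddition with SO2 loss and aromatization forms C2–C3 and C1–C6, closes ring A and places four substituents with no regiochemical choice. Para-bromination of the resulting phenol at C4 finishes the target.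

Key step: step 4

Remark: the target has no stereocentre. The transient cycloadduct and cyclohexadiene of the key step are drawn as one racemic diastereomer (aryloxy cis to silyloxy, both endo in the cycloadduct), and every other isomer would converge on the same arene.

Step 1
Reactants: 1 2,5-dibromothiophene
Product: 3 2,5-dibromothiophene 1,1-dioxide, via sulfoxide 2 (not isolated)
Conditions: urea·H2O2, (CF3CO)2O, MeCN, 0 °C → rt
Reagents that add atoms: hydrogen peroxide as its urea adduct, OO.NC(N)=O, which delivers both oxygens through trifluoroperacetic acid, OOC(=O)C(F)(F)F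
Why: Peracid oxidation of sulfide to sulfone, known for halothiophenes, should work because trifluoroperacetic acid is electrophilic enough for the electron-poor sulfur, oxidizes sulfoxide 2 faster than 2 can dimerize, and gives a dioxide that the two α-bromines make storable.

Step 2
Reactants: 4 2-bromophenol; 5 methyl bromoacetate
Product: 6 methyl 2-(2-bromophenoxy)acetate
Conditions: K2CO3, acetone, reflux
Reagents that add atoms: none
Why: Williamson ether synthesis, in which the phenoxide formed by K2CO3 displaces bromide from the unhindered, carbonyl-activated primary carbon of 5 (SN2) while the ester and the aryl bromide are inert to the mild base.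

Step 3
Reactants: 6 methyl 2-(2-bromophenoxy)acetate
Product: 8 (Z)-[2-(2-bromophenoxy)-1-methoxyethenoxy]trimethylsilane, via lithium enolate 7 (not isolated)
Conditions: LiN(iPr)2 (1.1 equiv), THF, −78 °C; Me3SiCl (1.3 equiv), −78 °C → rt; pentane, filtration under N2, bulb-to-bulb distillation (amine-free)
Reagents that add atoms: chlorotrimethylsilane, C[Si](C)(C)Cl
Why: Standard kinetic ester enolization and O-silylation, in which the α-CH2 is far more acidic than any aryl C–H (so the aryl bromide is left alone at −78 °C), chelated enolate 7 holds OLi cis to the aryloxy oxygen, and silicon is taken up on oxygen to give mainly the Z acetal, whose geometry has no bearing on the later product.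

Step 4
Reactants: 3 2,5-dibromothiophene 1,1-dioxide; 8 (Z)-[2-(2-bromophenoxy)-1-methoxyethenoxy]trimethylsilane
Product: 12 3,6-dibromo-2-(2-bromophenoxy)phenol, via bicyclic sulfone 9 (not isolated), via cyclohexadiene acetal 10 (not isolated), via aryl silyl ether 11 (not isolated)
Conditions: 8 (2 equiv), PhMe, 80 °C, slow N2 sweep; evaporate; KHF2 (3 equiv), MeOH–THF, rt
Reagents that add atoms: none
Why: The sulfonyl group and both bromines lower the LUMO of diene 3, so the high HOMO of ketene acetal 8 adds across the two α-carbons of the dioxide in an inverse-electron-demand Diels–Alder reaction, suprafacial on each partner, which makes C2–C3 and C1–C6 and closes ring A by an intermolecular [4+2] annulation (four diene carbons plus two alkene carbons) in bicyclic sulfone 9. Strained 9 expels SO2 cheletropically to cyclohexadiene 10, whose C1 acetal loses methoxide to a silyloxy-stabilized arenium ion that sheds the C2 proton to give aryl silyl ether 11; KHF2 then cleaves O–Si to phenol 12 and takes any surviving 10 to 12 by desilylation and methanol loss. The closest known chemistry is the cycloaddition of halogenated thiophene 1,1-dioxides to enol ethers, enamines and other electron-rich alkenes with spontaneous SO2 extrusion, together with the aromatizing use of ketene acetals toward 2-pyranones and azadienes. The four stereocentres of 9 and the two of 10 (aryloxy cis to silyloxy, carried over from the Z alkene) vanish on aromatization, so no stereocontrol is required. Both orientations of 8 on 3 are identical because a mirror plane runs through sulfur, and the aryloxy group is retained because C1 has no hydrogen for a 1,2-elimination across C1–C2. The selectivity needed is ring closure over addition–elimination at a C–Br carbon, which neutral, Lewis-acid-free heating in a non-polar solvent favours (a stepwise zwitterion formed at C–Br can still collapse to 9), while the small Me3Si group limits crowding at the C1–C6 bond and the second equivalent of 8 absorbs methanol and SO2-derived acid.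

Step 5
Reactants: 12 3,6-dibromo-2-(2-bromophenoxy)phenol
Product: 13 3,4,6-tribromo-2-(2-bromophenoxy)phenol (target)
Conditions: Br2 (1.0 equiv), NaOAc, AcOH, rt
Reagents that add atoms: bromine, BrBr
Why: Electrophilic aromatic bromination, in which the acidic dibromophenol reacts in the acetate buffer through its phenoxide, whose only open ortho or para site is C4 (C2 and C6 are occupied), so ring A should outrun the weakly activated aryl-ether ring B and the meta position C5, and one equivalent of Br2 should stop at 13.

Compound list
1 | 2,5-dibromothiophene | Brc1ccc(Br)s1 | starting material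
2 | 2,5-dibromothiophene 1-oxide (not isolated) | O=S1C(Br)=CC=C1Br | intermediate
3 | 2,5-dibromothiophene 1,1-dioxide | O=S1(=O)C(Br)=CC=C1Br | intermediate
4 | 2-bromophenol | Oc1ccccc1Br | starting material
5 | methyl bromoacetate | COC(=O)CBr | starting material
6 | methyl 2-(2-bromophenoxy)acetate | COC(=O)COc1ccccc1Br | intermediate
7 | lithium (E)-2-(2-bromophenoxy)-1-methoxyethen-1-olate, OLi cis to the aryloxy group (not isolated) | CO/C(O[Li])=C/Oc1ccccc1Br | intermediate
8 | (Z)-[2-(2-bromophenoxy)-1-methoxyethenoxy]trimethylsilane | CO/C(O[Si](C)(C)C)=C/Oc1ccccc1Br | intermediate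
9 | rac-1,4-dibromo-5-endo-(2-bromophenoxy)-6-exo-methoxy-6-endo-(trimethylsilyloxy)-7-thiabicyclo[2.2.1]hept-2-ene 7,7-dioxide (not isolated) | CO[C@@]1(O[Si](C)(C)C)[C@H](Oc3ccccc3Br)[C@]2(Br)C=C[C@@]1(Br)S2(=O)=O | intermediate
10 | rac-{[2,5-dibromo-6-(2-bromophenoxy)-1-methoxycyclohexa-2,4-dien-1-yl]oxy}trimethylsilane, aryloxy cis to silyloxy (not isolated) | CO[C@]1(O[Si](C)(C)C)C(Br)=CC=C(Br)[C@H]1Oc1ccccc1Br | intermediate
11 | [3,6-dibromo-2-(2-bromophenoxy)phenoxy]trimethylsilane (not isolated) | C[Si](C)(C)Oc1c(Br)ccc(Br)c1Oc1ccccc1Br | intermediate
12 | 3,6-dibromo-2-(2-bromophenoxy)phenol | Oc1c(Br)ccc(Br)c1Oc1ccccc1Br | intermediate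
13 | 3,4,6-tribromo-2-(2-bromophenoxy)phenol | Oc1c(Br)cc(Br)c(Br)c1Oc1ccccc1Br | target

Total step count: 5
Longest linear sequence: 4 steps (4 → 6 → 8 → 12 → 13, steps 2 to 5); step 1 is the short convergent branch.

Steps most likely to fail

1. Step 4. Three things may go wrong.
- The electron-rich alkene may act as a conjugate donor at a bromine-bearing carbon and end in bromide loss or silyl transfer instead of ring closure.
- Crowding at the new C1–C6 bond may slow the cycloaddition until the dioxide self-condenses.
- The acetal may lose silanol in place of methanol during aromatization.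

The fallback sets out from 4 and returns at 12; it buys ring A ready-made and forms the ether bond instead. 2-Bromophenol 4 displaces fluoride from commercial 3,6-dibromo-2-fluorobenzaldehyde (O=Cc1c(F)c(Br)ccc1Br) with K2CO3 in DMF at 80 °C. This SNAr reaction is activated by the ortho formyl group, with fluoride leaving far faster than bromide, and should give 3,6-dibromo-2-(2-bromophenoxy)benzaldehyde F1. Baeyer–Villiger oxidation with mCPBA in CH2Cl2, where the ortho aryloxy donor favours aryl migration, should give 3,6-dibromo-2-(2-bromophenoxy)phenyl formate F2. K2CO3 in MeOH then cleaves F2 to 12.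

2. Step 5. Bromine may attack ring B para to the ether oxygen, or a second bromination may occur at C5, because ring A is slowed by two bromines and a meta aryloxy group.

The fallback sets out from 12 and returns at 13; it introduces C4–Br through nitrogen.
- In aq. NaOH at 0 °C, 12 couples with 4-nitrobenzenediazonium tetrafluoroborate, an electrophile that only a phenoxide ring accepts and that enters once, at the free para position. This should give (E)-3,6-dibromo-2-(2-bromophenoxy)-4-[(4-nitrophenyl)diazenyl]phenol F3.
- Na2S2O4 in aq. EtOH cleaves the azo bond to 4-amino-3,6-dibromo-2-(2-bromophenoxy)phenol F4.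
- Diazotization with NaNO2 in aq. HBr at 0 °C gives 2,5-dibromo-3-(2-bromophenoxy)-4-hydroxybenzenediazonium bromide F5.
- A Sandmeyer reaction of F5 with CuBr should deliver 13.

3. Step 1. Self-dimerization of the sulfoxide may outrun the second oxygen transfer, or the ring may be degraded oxidatively by the strong peracid.

The fallback sets out from 1 and returns at 3; it oxidizes an electron-rich, shielded surrogate and installs the bromines afterwards.
- Double bromine–lithium exchange of 1 with n-BuLi in THF at −78 °C gives 2,5-dilithiothiophene F6.
- Me3SiCl converts F6 into 2,5-bis(trimethylsilyl)thiophene F7.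
- mCPBA in CH2Cl2 oxidizes this more nucleophilic sulfur to 2,5-bis(trimethylsilyl)thiophene 1,1-dioxide F8, whose silyl groups block dimerization.
- Ipso-bromodesilylation of F8 with Br2 and AgBF4 in CH2Cl2 should give 3.

Further compounds
F1 | step 4 | 3,6-dibromo-2-(2-bromophenoxy)benzaldehyde | O=Cc1c(Br)ccc(Br)c1Oc1ccccc1Br
F2 | step 4 | 3,6-dibromo-2-(2-bromophenoxy)phenyl formate | O=COc1c(Br)ccc(Br)c1Oc1ccccc1Br
F3 | step 5 | (E)-3,6-dibromo-2-(2-bromophenoxy)-4-[(4-nitrophenyl)diazenyl]phenol | Oc1c(Br)cc(/N=N/c2ccc(cc2)[N+](=O)[O-])c(Br)c1Oc1ccccc1Br
F4 | step 5 | 4-amino-3,6-dibromo-2-(2-bromophenoxy)phenol | Nc1cc(Br)c(O)c(Oc2ccccc2Br)c1Br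
F5 | step 5 | 2,5-dibromo-3-(2-bromophenoxy)-4-hydroxybenzenediazonium bromide | N#[N+]c1cc(Br)c(O)c(Oc2ccccc2Br)c1Br.[Br-]
F6 | step 1 | 2,5-dilithiothiophene | [Li]c1ccc([Li])s1
F7 | step 1 | 2,5-bis(trimethylsilyl)thiophene | C[Si](C)(C)c1ccc([Si](C)(C)C)s1
F8 | step 1 | 2,5-bis(trimethylsilyl)thiophene 1,1-dioxide | C[Si](C)(C)C1=CC=C([Si](C)(C)C)S1(=O)=O
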